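The readings were computed for an exercise, noise included.

The decision is whether to run this flask for its excess or for its conversion, and these minutes give the reckoning for it.

in all of them: precatalyst 0.1 mol%
- Thursday's: left-handed substrate 0.12 M; right-handed substrate 0.12 M; partner 2.5 equiv; free catalyst 10 mol%; run made earlier
- Friday's: left-handed substrate 0.19 M; right-handed substrate 0.19 M; partner 2.5 equiv; free catalyst 10 mol%; run made earlier
- Saturday's: left-handed substrate 0.25 M; right-handed substrate 0.25 M; partner 2.5 equiv; free catalyst 15 mol%; run made earlier
- flask: left-handed substrate 0.25 M; right-handed substrate 0.25 M; partner 2.50 equiv; free catalyst 10 mol%; time 10 min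
- Thursday's (time / min: left-handed product / %, right-handed product / %): 0.667: 16, 9; 2.00: 28, 19; 4.00: 33, 23; 5.00: 33, 26; 8.00: 39, 24; 10.0: 41, 29
- Friday's (time / min: left-handed product / %, right-handed product / %): 0.833: 34, 20; 1.33: 36, 22; 2.00: 35, 26; 4.00: 41, 33; 6.00: 43, 34; 10.0: 43, 36
- Saturday's (time / min: left-handed product / %, right-handed product / %): 0.833: 43, 32; 2.50: 49, 42; 5.00: 47, 46; 8.00: 48, 46; 10.0: 48, 43

(scatter of a reading: 1.5 percentage points)
- free catalyst is single-handed; left-handed substrate and right-handed substrate are mirror images of each other, charged as a racemate, each of them at the stated concentration
- an excess is below zero if the other one leads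
1. excess of left-handed product over right-handed product in the product at 12 s
2. excess of left-handed product over right-handed product in the product at 10 min
3. part of the left-handed substrate and right-handed substrate charged together that has reacted at 10 min

Ines proposed one measure, a hand's exposure: the logarithm of its charge over what is left of it. From Thursday's reading at 10.0 min she read 1.98 for the selectivity factor, the left-handed exposure over the right-handed. She argued that this ratio should carry both ends of the flask.

Tomas took the early end. He said the excess starts from the selectivity factor less one over the same factor plus one, here 32.8%. He assumed the rate follows catalyst times partner, so he scaled Thursday's first right-handed exposure by the square of the concentration and by the time. That gave 0.258 at 12 s, and so an excess of 27.5%.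

Ines took the late end. She assumed the plateau exposure follows the catalyst concentration and scaled Friday's last right-handed exposure to this flask, which gave 1.67. Multiplying by the selectivity factor gives the left-handed exposure, and the two remainders then give an excess of 8.54% and a conversion of 88.8% at 10 min.

The forecast, close to this, gave 27% (20% to 34%), 9% (5% to 13%) and 87% (82% to 91%), on the view that “this looks like a fast catalyst that dies rather than substrate running out”.

The flask gives an excess of 23.0% at 12 s, an excess of 8.57% at 10 min and a conversion of 87.9% at 10 min, with partner, the limiting reagent, down to 1.8% of its charge at 10.0 min. Right-handed substrate in this flask stands at 18% of its charge, and raising that remainder to the power 1.98 gives 3.52% of its charge for the left-handed substrate, while the flask holds more, 5.8%.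

    partner + precatalyst → racemization catalyst + spent reagent (k = 0.0320 L mol⁻¹ s⁻¹)
    2 partner → self-condensation product (k = 0.0130 L mol⁻¹ s⁻¹)
    partner + free catalyst + right-handed substrate → free catalyst + right-handed product (k = 2.80 L² mol⁻² s⁻¹)
    left-handed substrate + racemization catalyst ⇌ right-handed substrate + racemization catalyst, rate k4*[racemization catalyst]*[left-handed substrate] forward; the back reaction follows from the equilibrium constant (k = 0.890 L mol⁻¹ s⁻¹)
    free catalyst ⇌ dormant form (K = 0.880, k = 0.0250 s⁻¹)
    partner + free catalyst + left-handed substrate → free catalyst + left-handed product (k = 5.10 L² mol⁻² s⁻¹)

In the neighbouring flask with 0.620 equiv of partner, all else as in this flask, one partner per product covers 31.0% of both substrates together. Shared out by the selectivity factor, that conversion gives a right-handed exposure of 0.249 and an excess of 27.7%. At 10 min that neighbouring flask is computed to give an excess of 24.7% at 29.3% conversion.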